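## Retrosynthetic overview

1. Target 24 ⇐ one-pot face-selective syn-hydrogenation and global debenzylation of the tetraaryl 4,5-dihydrofuran 22; this sets oxolane C2 and C3 last and replaces the usual biomimetic oxidative 8–8' coupling of stilbenes.
2. 22 ⇐ Pd-catalysed arylative 5-endo-dig cyclisation that joins anti-alkynol 21 (fragment B) to aryl bromide 13 (fragment A), forming O1–C2 and C3–aryl in one step.
3. 21 ⇐ Pd/Et2Zn umpolung propargylation of 4-(benzyloxy)benzaldehyde with the (S)-propargylic benzoate 18 (sets oxolane C4 and C5); 18 ⇐ catalytic asymmetric alkynylation.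
4. 13 ⇐ enantioselective dirhodium-carbene C–H insertion of a diaryldiazomethane, then C2 epimerisation to the trans (2S,3S) dihydrobenzofuran.
5. Ring order: dihydrobenzofuran (step 7) → dihydrofuran (step 12) → oxolane by saturation (step 13).

Assumption: compounds 1, 8, 14, 15 and 19 are bought, and for each chiral ligand or catalyst the enantiomer named is the one taken to give the drawn configuration (its mirror image is used, with no other change, if a first run shows the opposite sense).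

## Fragment A (steps 1–8)

Step 1
Reactants: 1 1,3-bis(benzyloxy)-5-bromobenzene
Product: 3 2,4-bis(benzyloxy)-6-bromobenzaldehyde, via iminium salt 2 (not isolated)
Conditions: POCl3, DMF, 0 → 90 °C; then H2O
Reagents that add atoms: N,N-dimethylformamide, CN(C)C=O; water, O
Why: Vilsmeier–Haack formylation, in which the chloroiminium electrophile attacks the position ortho to bromine and para to one benzyloxy group (less hindered than the site flanked by both ethers, as in the dimethoxy analogue) and water hydrolyses iminium 2 to the aldehyde; no stereocentre is formed.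

Step 2
Reactants: 3 2,4-bis(benzyloxy)-6-bromobenzaldehyde; 1 1,3-bis(benzyloxy)-5-bromobenzene (second portion, converted into the Grignard reagent)
Product: 5 rac-[2,4-bis(benzyloxy)-6-bromophenyl][3,5-bis(benzyloxy)phenyl]methanol, via arylmagnesium bromide 4 (not isolated)
Conditions: Mg, THF, 50 °C; then 3, THF, 0 °C; then H2O
Reagents that add atoms: none
Why: Grignard addition of aryl nucleophile 4 to the aldehyde is fast at 0 °C and leaves the aryl bromide of 3 untouched; the new carbinol centre is racemic and is erased in step 3.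

Step 3
Reactants: 5 rac-[2,4-bis(benzyloxy)-6-bromophenyl][3,5-bis(benzyloxy)phenyl]methanol
Product: 6 [2,4-bis(benzyloxy)-6-bromophenyl][3,5-bis(benzyloxy)phenyl]methanone
Conditions: MnO2 (20 equiv), CH2Cl2, 23 °C
Reagents that add atoms: none
Why: MnO2 oxidation of a doubly benzylic alcohol stops cleanly at the diaryl ketone and tolerates the aryl bromide and benzyl ethers; no stereocentre remains.

Step 4
Reactants: 6 [2,4-bis(benzyloxy)-6-bromophenyl][3,5-bis(benzyloxy)phenyl]methanone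
Product: 7 [4-(benzyloxy)-2-bromo-6-hydroxyphenyl][3,5-bis(benzyloxy)phenyl]methanone
Conditions: MgBr2·OEt2 (3 equiv), PhMe–Et2O, 80 °C; then H2O
Reagents that add atoms: none
Why: Chelation-controlled ether cleavage, in which magnesium bridges the ketone oxygen and the ortho ether oxygen so that bromide removes only that benzyl group by SN2 attack, leaving the para and meta benzyl ethers intact.

Step 5
Reactants: 7 [4-(benzyloxy)-2-bromo-6-hydroxyphenyl][3,5-bis(benzyloxy)phenyl]methanone; 8 1-(benzyloxy)-4-(chloromethyl)benzene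
Product: 9 [4-(benzyloxy)-2-{[4-(benzyloxy)phenyl]methoxy}-6-bromophenyl][3,5-bis(benzyloxy)phenyl]methanone
Conditions: K2CO3, KI (cat.), DMF, 60 °C
Reagents that add atoms: none
Why: Williamson etherification of the ortho-phenoxide with the activated benzylic chloride installs the OCH2 group whose carbon becomes C2 of the dihydrobenzofuran.

Step 6
Reactants: 9 [4-(benzyloxy)-2-{[4-(benzyloxy)phenyl]methoxy}-6-bromophenyl][3,5-bis(benzyloxy)phenyl]methanone
Product: 10 hydrazone of ketone 9 (E/Z mixture)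
Conditions: N2H4·H2O (20 equiv), AcOH (cat.), EtOH, 80 °C
Reagents that add atoms: hydrazine (as hydrate), NN
Why: Acid-catalysed condensation of the diaryl ketone with excess hydrazine gives the N-unsubstituted hydrazone (excess reagent suppresses azine formation), whose C=N geometry is irrelevant.

Step 7
Reactants: 10 hydrazone of ketone 9
Product: 12 (2R,3S)-6-(benzyloxy)-2-[4-(benzyloxy)phenyl]-3-[3,5-bis(benzyloxy)phenyl]-4-bromo-2,3-dihydro-1-benzofuran (cis), via diaryldiazomethane 11 (not isolated)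
Conditions: MnO2, CH2Cl2, 0 °C; filter; Rh2(S-PTAD)4 (1 mol %), CH2Cl2, 0 °C
Reagents that add atoms: none
Why: MnO2 dehydrogenates the hydrazone to diazo compound 11, and the chiral dirhodium tetracarboxylate (dirhodium tetrakis[(S)-(1-adamantyl)(N-phthalimido)acetate]) converts it into a donor/donor carbene that undergoes 1,5 C–H insertion into the benzylic ether CH2 (the known enantioselective benzodihydrofuran synthesis), the ligand sphere fixing C3 as S and the insertion giving the cis 2,3-diaryl isomer kinetically.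

Step 8
Reactants: 12 (2R,3S)-cis-dihydrobenzofuran bromide
Product: 13 (2S,3S)-6-(benzyloxy)-2-[4-(benzyloxy)phenyl]-3-[3,5-bis(benzyloxy)phenyl]-4-bromo-2,3-dihydro-1-benzofuran (trans)
Conditions: TFA (5 equiv), CH2Cl2, 0 → 23 °C
Reagents that add atoms: none
Why: Acid-mediated epimerisation, in which reversible heterolysis of the O1–C2 bond to a 4-alkoxybenzyl cation and phenol followed by re-closure equilibrates C2 to the thermodynamically preferred trans isomer while the non-ionisable C3 (S) is untouched.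

## Fragment B (steps 9–11)

Step 9
Reactants: 14 1-(benzyloxy)-4-ethynylbenzene; 15 3,5-bis(benzyloxy)benzaldehyde
Product: 17 (1S)-1-[3,5-bis(benzyloxy)phenyl]-3-[4-(benzyloxy)phenyl]prop-2-yn-1-ol, via alkynylzinc 16 (not isolated)
Conditions: Me2Zn (3 equiv), (R,R)-ProPhenol (10 mol %), Ph3P=O (20 mol %), PhMe, 0 °C; then 15; then H2O
Reagents that add atoms: none
Why: Catalytic asymmetric alkynylation, in which the dinuclear zinc–ProPhenol complex binds the aldehyde and alkynylzinc 16 and delivers the alkynyl group to one carbonyl face, setting the S carbinol centre.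

Step 10
Reactants: 17 (1S)-1-[3,5-bis(benzyloxy)phenyl]-3-[4-(benzyloxy)phenyl]prop-2-yn-1-ol
Product: 18 (1S)-1-[3,5-bis(benzyloxy)phenyl]-3-[4-(benzyloxy)phenyl]prop-2-yn-1-yl benzoate
Conditions: BzCl, Et3N, DMAP (cat.), CH2Cl2, 0 °C
Reagents that add atoms: benzoyl chloride, O=C(Cl)c1ccccc1
Why: DMAP-catalysed O-acylation proceeds with retention at the carbinol carbon; a benzoate is used because a sulfonate at this doubly activated benzylic propargylic position would ionise and racemise.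

Step 11
Reactants: 18 (1S)-propargylic benzoate; 19 4-(benzyloxy)benzaldehyde
Product: 21 (1R,2R)-1,4-bis[4-(benzyloxy)phenyl]-2-[3,5-bis(benzyloxy)phenyl]but-3-yn-1-ol (anti), via allenylzinc 20 (not isolated)
Conditions: Pd(OAc)2 (5 mol %), PPh3 (5 mol %), Et2Zn (3 equiv), THF, −20 °C; 19, −20 → 0 °C; then H2O
Reagents that add atoms: none
Why: Marshall–Tamaru umpolung propargylation, in which zerovalent palladium displaces the benzoate in an anti SN2' sense, transmetalation with Et2Zn gives the axially chiral allenylzinc 20 with retention, and its closed six-membered SE2' transition state forms the C–C bond syn to zinc with the aldehyde aryl group turned away from the allenyl aryl group, so the S benzoate gives the 2R centre (net inversion) and the anti relationship gives 1R.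

## Union and end game (steps 12–13)

Step 12
Reactants: 21 (1R,2R)-anti-alkynol; 13 (2S,3S)-dihydrobenzofuran bromide
Product: 22 (2S,3S)-6-(benzyloxy)-2-[4-(benzyloxy)phenyl]-4-{(4R,5R)-2,5-bis[4-(benzyloxy)phenyl]-4-[3,5-bis(benzyloxy)phenyl]-4,5-dihydrofuran-3-yl}-3-[3,5-bis(benzyloxy)phenyl]-2,3-dihydro-1-benzofuran
Conditions: Pd2(dba)3 (2.5 mol %), XPhos (10 mol %), K2CO3 (2 equiv), MeCN, 60 °C
Reagents that add atoms: none
Why: Proposed new method: oxidative addition of bromide 13 to zerovalent palladium gives an electrophilic arylpalladium bromide that activates the alkyne of 21, the hydroxyl attacks anti in a 5-endo-dig sense at the aryl-bearing alkyne carbon, and reductive elimination from the vinyl(aryl)palladium forms the C3–aryl bond; the closest known reaction is the Cacchi-type oxypalladation/reductive-elimination annulation of 2-alkynylphenols with aryl halides to 2,3-disubstituted benzofurans, and none of the four existing sp3 stereocentres is touched.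

Step 13
Reactants: 22 heptabenzyl tetraaryl dihydrofuran
Product: 24 5-[(2S,3S)-4-[(2R,3R,4S,5R)-4-(3,5-dihydroxyphenyl)-2,5-bis(4-hydroxyphenyl)oxolan-3-yl]-6-hydroxy-2-(4-hydroxyphenyl)-2,3-dihydro-1-benzofuran-3-yl]benzene-1,3-diol (CNP0202577.4), via heptaphenol dihydrofuran 23 (not isolated)
Conditions: H2 (4 atm), Pd(OH)2/C, NaHCO3 (solid), EtOAc–MeOH (1:1), 25 °C
Reagents that add atoms: none
Why: Heterogeneous hydrogenation over palladium, in which the benzyl ethers are hydrogenolysed first to 23 and the tetrasubstituted enol ether then takes up H2 by syn addition from the face opposite the allylic C4 aryl group (held pseudo-axial by A(1,2) strain against the C3 aryl group, the C5 aryl group being one atom further from the alkene), so the C2, C3 and C4 aryl groups end up mutually cis with C5 trans, i.e. 2R,3R.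

## Compound list

1 | 1,3-bis(benzyloxy)-5-bromobenzene | Brc1cc(OCc2ccccc2)cc(OCc2ccccc2)c1 | starting material
2 | {[2,4-bis(benzyloxy)-6-bromophenyl]methylidene}dimethylazanium dichlorophosphate | C[N+](C)=Cc1c(Br)cc(OCc2ccccc2)cc1OCc1ccccc1.[O-]P(=O)(Cl)Cl | intermediate
3 | 2,4-bis(benzyloxy)-6-bromobenzaldehyde | O=Cc1c(Br)cc(OCc2ccccc2)cc1OCc1ccccc1 | intermediate
4 | [3,5-bis(benzyloxy)phenyl]magnesium bromide | Br[Mg]c1cc(OCc2ccccc2)cc(OCc2ccccc2)c1 | intermediate
5 | rac-[2,4-bis(benzyloxy)-6-bromophenyl][3,5-bis(benzyloxy)phenyl]methanol | OC(c1cc(OCc2ccccc2)cc(OCc2ccccc2)c1)c1c(Br)cc(OCc2ccccc2)cc1OCc1ccccc1 | intermediate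
6 | [2,4-bis(benzyloxy)-6-bromophenyl][3,5-bis(benzyloxy)phenyl]methanone | O=C(c1cc(OCc2ccccc2)cc(OCc2ccccc2)c1)c1c(Br)cc(OCc2ccccc2)cc1OCc1ccccc1 | intermediate
7 | [4-(benzyloxy)-2-bromo-6-hydroxyphenyl][3,5-bis(benzyloxy)phenyl]methanone | O=C(c1cc(OCc2ccccc2)cc(OCc2ccccc2)c1)c1c(Br)cc(OCc2ccccc2)cc1O | intermediate
8 | 1-(benzyloxy)-4-(chloromethyl)benzene | ClCc1ccc(OCc2ccccc2)cc1 | starting material
9 | [4-(benzyloxy)-2-{[4-(benzyloxy)phenyl]methoxy}-6-bromophenyl][3,5-bis(benzyloxy)phenyl]methanone | O=C(c1cc(OCc2ccccc2)cc(OCc2ccccc2)c1)c1c(Br)cc(OCc2ccccc2)cc1OCc1ccc(OCc2ccccc2)cc1 | intermediate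
10 | hydrazone of 9 (E/Z mixture, C=N geometry not defined) | NN=C(c1cc(OCc2ccccc2)cc(OCc2ccccc2)c1)c1c(Br)cc(OCc2ccccc2)cc1OCc1ccc(OCc2ccccc2)cc1 | intermediate
11 | [4-(benzyloxy)-2-{[4-(benzyloxy)phenyl]methoxy}-6-bromophenyl][3,5-bis(benzyloxy)phenyl]diazomethane | [N-]=[N+]=C(c1cc(OCc2ccccc2)cc(OCc2ccccc2)c1)c1c(Br)cc(OCc2ccccc2)cc1OCc1ccc(OCc2ccccc2)cc1 | intermediate
12 | (2R,3S)-6-(benzyloxy)-2-[4-(benzyloxy)phenyl]-3-[3,5-bis(benzyloxy)phenyl]-4-bromo-2,3-dihydro-1-benzofuran (cis) | C(c1ccccc1)Oc1ccc([C@@H]2Oc3cc(OCc4ccccc4)cc(Br)c3[C@@H]2c2cc(OCc3ccccc3)cc(OCc3ccccc3)c2)cc1 | intermediate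
13 | (2S,3S)-6-(benzyloxy)-2-[4-(benzyloxy)phenyl]-3-[3,5-bis(benzyloxy)phenyl]-4-bromo-2,3-dihydro-1-benzofuran (trans) | C(c1ccccc1)Oc1ccc([C@H]2Oc3cc(OCc4ccccc4)cc(Br)c3[C@@H]2c2cc(OCc3ccccc3)cc(OCc3ccccc3)c2)cc1 | intermediate
14 | 1-(benzyloxy)-4-ethynylbenzene | C#Cc1ccc(OCc2ccccc2)cc1 | starting material
15 | 3,5-bis(benzyloxy)benzaldehyde | O=Cc1cc(OCc2ccccc2)cc(OCc2ccccc2)c1 | starting material
16 | {[4-(benzyloxy)phenyl]ethynyl}(methyl)zinc | C[Zn]C#Cc1ccc(OCc2ccccc2)cc1 | intermediate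
17 | (1S)-1-[3,5-bis(benzyloxy)phenyl]-3-[4-(benzyloxy)phenyl]prop-2-yn-1-ol | O[C@H](C#Cc1ccc(OCc2ccccc2)cc1)c1cc(OCc2ccccc2)cc(OCc2ccccc2)c1 | intermediate
18 | (1S)-1-[3,5-bis(benzyloxy)phenyl]-3-[4-(benzyloxy)phenyl]prop-2-yn-1-yl benzoate | O=C(O[C@H](C#Cc1ccc(OCc2ccccc2)cc1)c1cc(OCc2ccccc2)cc(OCc2ccccc2)c1)c1ccccc1 | intermediate
19 | 4-(benzyloxy)benzaldehyde | O=Cc1ccc(OCc2ccccc2)cc1 | starting material
20 | (M)-{1-[4-(benzyloxy)phenyl]-3-[3,5-bis(benzyloxy)phenyl]propa-1,2-dien-1-yl}(ethyl)zinc | CC[Zn]C(c1ccc(OCc2ccccc2)cc1)=[C@]=C([H])c1cc(OCc2ccccc2)cc(OCc2ccccc2)c1 | intermediate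
21 | (1R,2R)-1,4-bis[4-(benzyloxy)phenyl]-2-[3,5-bis(benzyloxy)phenyl]but-3-yn-1-ol (anti) | C(#Cc1ccc(OCc2ccccc2)cc1)[C@@H](c1cc(OCc2ccccc2)cc(OCc2ccccc2)c1)[C@H](c1ccc(OCc2ccccc2)cc1)O | intermediate
22 | (2S,3S)-6-(benzyloxy)-2-[4-(benzyloxy)phenyl]-4-{(4R,5R)-2,5-bis[4-(benzyloxy)phenyl]-4-[3,5-bis(benzyloxy)phenyl]-4,5-dihydrofuran-3-yl}-3-[3,5-bis(benzyloxy)phenyl]-2,3-dihydro-1-benzofuran | C(c1ccccc1)Oc1ccc([C@H]2Oc3cc(OCc4ccccc4)cc(C4=C(c5ccc(OCc6ccccc6)cc5)O[C@@H](c5ccc(OCc6ccccc6)cc5)[C@@H]4c4cc(OCc5ccccc5)cc(OCc5ccccc5)c4)c3[C@@H]2c2cc(OCc3ccccc3)cc(OCc3ccccc3)c2)cc1 | intermediate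
23 | 5-[(2S,3S)-4-[(4R,5R)-4-(3,5-dihydroxyphenyl)-2,5-bis(4-hydroxyphenyl)-4,5-dihydrofuran-3-yl]-6-hydroxy-2-(4-hydroxyphenyl)-2,3-dihydro-1-benzofuran-3-yl]benzene-1,3-diol | Oc1ccc([C@H]2Oc3cc(O)cc(C4=C(c5ccc(O)cc5)O[C@@H](c5ccc(O)cc5)[C@@H]4c4cc(O)cc(O)c4)c3[C@@H]2c2cc(O)cc(O)c2)cc1 | intermediate
24 | 5-[(2S,3S)-4-[(2R,3R,4S,5R)-4-(3,5-dihydroxyphenyl)-2,5-bis(4-hydroxyphenyl)oxolan-3-yl]-6-hydroxy-2-(4-hydroxyphenyl)-2,3-dihydro-1-benzofuran-3-yl]benzene-1,3-diol | Oc1ccc([C@H]2Oc3cc(O)cc([C@H]4[C@@H](c5cc(O)cc(O)c5)[C@H](c5ccc(O)cc5)O[C@H]4c4ccc(O)cc4)c3[C@@H]2c2cc(O)cc(O)c2)cc1 | target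

## Step count and risk

Total steps: 13. Longest linear sequence: 10 steps (steps 1–8, then 12 and 13); fragment B is 3 steps (9–11).

The three steps most likely to fail are 11, 12 and 13.

Step 11 may lose enantiopurity or anti selectivity, because the doubly activated benzoate can ionise and a 1,3-diaryl allenyl metal can racemise or react through its propargyl isomer. The fallback moves stereocontrol from the substrate to the reagent. It sets out from alcohol 17, which is deoxygenated (Et3SiH, BF3·OEt2, CH2Cl2, −40 °C) to the achiral 1-(benzyloxy)-4-{3-[3,5-bis(benzyloxy)phenyl]prop-1-yn-1-yl}benzene F1. This propyne is lithiated (n-BuLi, THF, −78 °C), converted into a chiral allenylborane with Ipc2BOMe of the required hand and then BF3·OEt2, and added to aldehyde 19 through the same closed SE2' transition state, with oxidative work-up. The sequence comes back to the route at alkynol 21.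

Step 12 is new chemistry and may be diverted by oxidation of the secondary alcohol by the arylpalladium species, by syn-carbopalladation, or by base-induced alkyne-to-allene isomerisation at the benzylic propargylic C–H. The fallback separates ring closure from C–C bond formation and sets out from alkynol 21 and bromide 13. Iodoetherification of 21 (I2, NaHCO3, MeCN, 0 °C, 5-endo-dig) gives (2R,3S)-2,5-bis[4-(benzyloxy)phenyl]-3-[3,5-bis(benzyloxy)phenyl]-4-iodo-2,3-dihydrofuran F2. Miyaura borylation of 13 (B2pin2, Pd(dppf)Cl2, KOAc, dioxane, 90 °C) gives the pinacol boronate of the (2S,3S)-dihydrobenzofuran F3. Suzuki–Miyaura coupling of the two (Pd(OAc)2, SPhos, K3PO4, PhMe–H2O, 80 °C) comes back to the route at dihydrofuran 22.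

Step 13 may deliver hydrogen to the wrong face, since the C5 aryl group shields the face opposite to the C4 aryl group. The long exposure needed for a tetrasubstituted alkene may also hydrogenolyse the benzylic C–O bonds of the oxolane or dihydrobenzofuran. The fallback replaces substrate control by catalyst control and separates the two events; it sets out from dihydrofuran 22. Homogeneous hydrogenation with a chiral iridium P,N complex, [Ir(cod)((S)-tBu-PHOX)]BArF (H2 50 atm, CH2Cl2, 25 °C, ligand antipode chosen for bottom-face delivery), leaves the benzyl ethers intact. It gives the heptabenzyl ether of the target, (2S,3S)-6-(benzyloxy)-2-[4-(benzyloxy)phenyl]-4-{(2R,3R,4S,5R)-2,5-bis[4-(benzyloxy)phenyl]-4-[3,5-bis(benzyloxy)phenyl]oxolan-3-yl}-3-[3,5-bis(benzyloxy)phenyl]-2,3-dihydro-1-benzofuran F4. A short separate hydrogenolysis (H2 1 atm, Pd/C, EtOAc, 25 °C) then comes back to the route at target 24.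

## Further compounds

F1 | step 11 | 1-(benzyloxy)-4-{3-[3,5-bis(benzyloxy)phenyl]prop-1-yn-1-yl}benzene | C(#Cc1ccc(OCc2ccccc2)cc1)Cc1cc(OCc2ccccc2)cc(OCc2ccccc2)c1
F2 | step 12 | (2R,3S)-2,5-bis[4-(benzyloxy)phenyl]-3-[3,5-bis(benzyloxy)phenyl]-4-iodo-2,3-dihydrofuran | IC1=C(c2ccc(OCc3ccccc3)cc2)O[C@@H](c2ccc(OCc3ccccc3)cc2)[C@@H]1c1cc(OCc2ccccc2)cc(OCc2ccccc2)c1
F3 | step 12 | (2S,3S)-6-(benzyloxy)-2-[4-(benzyloxy)phenyl]-3-[3,5-bis(benzyloxy)phenyl]-4-(4,4,5,5-tetramethyl-1,3,2-dioxaborolan-2-yl)-2,3-dihydro-1-benzofuran | C(c1ccccc1)Oc1ccc([C@H]2Oc3cc(OCc4ccccc4)cc(B4OC(C)(C)C(C)(C)O4)c3[C@@H]2c2cc(OCc3ccccc3)cc(OCc3ccccc3)c2)cc1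
F4 | step 13 | (2S,3S)-6-(benzyloxy)-2-[4-(benzyloxy)phenyl]-4-{(2R,3R,4S,5R)-2,5-bis[4-(benzyloxy)phenyl]-4-[3,5-bis(benzyloxy)phenyl]oxolan-3-yl}-3-[3,5-bis(benzyloxy)phenyl]-2,3-dihydro-1-benzofuran | C(c1ccccc1)Oc1ccc([C@H]2Oc3cc(OCc4ccccc4)cc([C@H]4[C@@H](c5cc(OCc6ccccc6)cc(OCc6ccccc6)c5)[C@H](c5ccc(OCc6ccccc6)cc5)O[C@H]4c4ccc(OCc5ccccc5)cc4)c3[C@@H]2c2cc(OCc3ccccc3)cc(OCc3ccccc3)c2)cc1
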